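## Retrosynthetic overview

1. Numbering: C1 (bears C7H2OH), C2 (C=O), C3 (O-tigloyl), C4 (isopropyl), C5 (O-angeloyl), C6 (=CH). The plan rests on two features of the single cyclohexenone ring. C3–C4–C5 is an oxygen/alkyl/oxygen triad that reads 3,4-syn and 3,5-anti once the ring is opened, and C1=C6 is the one ring bond with no stereocentre at either atom.
2. The only ring is therefore formed last, by ring-closing metathesis across C1=C6 of an acyclic dienone that already carries both esters. Only the C7 silyl ether is removed afterwards.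
3. C1–C2 comes from a Nozaki–Hiyama–Kishi addition of a 2-iodoallyl silyl ether to the C2 aldehyde, followed by oxidation to the enone.
4. The C5 carbinol and the O3 tiglate arise together in an Evans–Tishchenko reduction of a β-hydroxy vinyl ketone with tiglaldehyde, which leaves O5 free for the angelate.
5. C3–C4 comes from an Evans syn-aldol of the (R)-benzyloxazolidinone isovalerimide with silyloxyacetaldehyde. C5–C6 comes from vinylmagnesium bromide and the Weinreb amide.

Key step: step 13

Remark on the chemistry: the carbinol centre created at C2 in the chromium-mediated coupling is assumed to form as a mixture of epimers. It is carried on as such because the next oxidation removes it. The locants C1–C7 above are also used for the open-chain intermediates.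

## Route

Step 1
Reactants: 1 (R)-4-benzyl-1,3-oxazolidin-2-one; 2 3-methylbutanoyl chloride (isovaleryl chloride)
Product: 4 (R)-4-benzyl-3-(3-methylbutanoyl)-1,3-oxazolidin-2-one, via N-lithio oxazolidinone 3 (not isolated)
Conditions: n-BuLi, THF, −78 °C; then 2, −78 → 0 °C
Reagents that add atoms: none
Why: N-acylation of the lithiated carbamate nitrogen with an acid chloride is the standard way of loading this auxiliary and does not touch its benzyl-bearing stereocentre.

Step 2
Reactants: 4 (R)-4-benzyl-3-(3-methylbutanoyl)-1,3-oxazolidin-2-one; 5 (tert-butyldimethylsilyloxy)acetaldehyde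
Product: 8 (R)-4-benzyl-3-[(2R,3R)-4-(tert-butyldimethylsilyloxy)-3-hydroxy-2-(propan-2-yl)butanoyl]-1,3-oxazolidin-2-one, via Z-boron enolate 6 (not isolated), via boron aldolate 7 (not isolated)
Conditions: Bu2BOTf, Et3N, CH2Cl2, 0 °C; then 5, −78 → 0 °C; then MeOH, pH 7 buffer (NaH2PO4/Na2HPO4), 30% H2O2, 0 °C
Reagents that add atoms: none
Why: Evans syn-aldol, in which soft enolisation gives the Z-boron enolate and a Zimmerman–Traxler chair with opposed imide dipoles brings the aldehyde to the enolate face away from the benzyl group, so that C4 and C3 are set syn and in the absolute sense (2R,3R in 8) that the (R)-auxiliary dictates.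

Step 3
Reactants: 8 the aldol adduct
Product: 9 (2R,3R)-4-(tert-butyldimethylsilyloxy)-3-hydroxy-N-methoxy-N-methyl-2-(propan-2-yl)butanamide
Conditions: MeNH(OMe)·HCl, AlMe3, THF, −20 → 0 °C; aq. potassium sodium tartrate work-up
Reagents that add atoms: N,O-dimethylhydroxylamine hydrochloride, CNOC.Cl
Why: Aluminium-amide transamination to the Weinreb amide, in which the free C3 hydroxyl binds aluminium and directs the amide nitrogen to the exocyclic imide carbonyl, which should outweigh the hindrance of the α-isopropyl group and release the auxiliary without disturbing C3 or C4.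

Step 4
Reactants: 9 the Weinreb amide
Product: 11 (4R,5R)-6-(tert-butyldimethylsilyloxy)-5-hydroxy-4-(propan-2-yl)hex-1-en-3-one, via magnesium chelate 10 (not isolated)
Conditions: CH2=CHMgBr (3.5 equiv), THF, −78 → 0 °C; inverse quench into cold 1 M HCl/Et2O
Reagents that add atoms: vinylmagnesium bromide, C=C[Mg]Br
Why: Grignard addition to a Weinreb amide, in which the reagent first deprotonates the hydroxyl and then adds once because the chelated adduct holds until the quench, while pouring into cold acid protonates the released MeNH(OMe) before it can add in a conjugate sense to the new vinyl ketone.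

Step 5
Reactants: 11 the β-hydroxy vinyl ketone; 12 tiglaldehyde, (E)-2-methylbut-2-enal
Product: 14 (2R,3S,4S)-1-(tert-butyldimethylsilyloxy)-4-hydroxy-3-(propan-2-yl)hex-5-en-2-yl (E)-2-methylbut-2-enoate, via samarium-bound hemiacetal 13 (not isolated)
Conditions: SmI2 (0.3 equiv) premixed with 12 (6 equiv), THF, −10 °C; then 11, −10 °C
Reagents that add atoms: none
Why: Evans–Tishchenko reduction, in which the C3 hydroxyl adds to tiglaldehyde, trivalent samarium ties the hemiacetal oxygen to the C5 ketone in a chair-like bicyclic transition state and the hemiacetal hydrogen passes intramolecularly to one face of C5, which sets C5 (S) 1,3-anti to C3, allows only 1,2-reduction of the enone, leaves the tiglate on O3 and the hydroxyl on C5, and, through the premixing, consumes all divalent samarium before the vinyl ketone arrives.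

Step 6
Reactants: 14 the C3 tiglate with free C5 hydroxyl; 15 angelic acid, (Z)-2-methylbut-2-enoic acid
Product: 17 (3S,4S,5R)-6-(tert-butyldimethylsilyloxy)-5-[(E)-2-methylbut-2-enoyloxy]-4-(propan-2-yl)hex-1-en-3-yl (Z)-2-methylbut-2-enoate, via mixed anhydride 16 (not isolated)
Conditions: 15, 2,4,6-Cl3C6H2COCl, Et3N, toluene, rt; then 14, 80 °C (no DMAP)
Reagents that add atoms: none
Why: Esterification through the 2,4,6-trichlorobenzoyl mixed anhydride (Yamaguchi-type activation without a nucleophilic catalyst), in which the alcohol attacks the less hindered angeloyl carbonyl directly, so that no reversible conjugate addition can turn the Z-enoate into the tiglate and C5 keeps its configuration because only the O–H bond is broken.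

Step 7
Reactants: 17 the diester silyl ether
Product: 18 (3S,4S,5R)-6-hydroxy-5-[(E)-2-methylbut-2-enoyloxy]-4-(propan-2-yl)hex-1-en-3-yl (Z)-2-methylbut-2-enoate
Conditions: HF·pyridine, pyridine, THF, 0 °C → rt
Reagents that add atoms: none
Why: Fluoride cleavage of the only silyl ether under buffered, weakly acidic conditions, which avoids the basic alkoxide that a tetraalkylammonium fluoride would create and so should keep the C3 tiglate from shifting to the new primary C2 hydroxyl.

Step 8
Reactants: 18 the primary alcohol
Product: 19 (3S,4S,5R)-5-[(E)-2-methylbut-2-enoyloxy]-6-oxo-4-(propan-2-yl)hex-1-en-3-yl (Z)-2-methylbut-2-enoate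
Conditions: Dess–Martin periodinane, CH2Cl2, 0 °C → rt; used crude
Reagents that add atoms: none
Why: Dess–Martin oxidation stops at the aldehyde and is free of base, so the α-acyloxy centre C3 should not enolise and the four alkenes are left alone.

Step 9
Reactants: 20 prop-2-yn-1-ol (propargyl alcohol)
Product: 21 2-iodoprop-2-en-1-ol
Conditions: NaI, Me3SiCl, H2O, MeCN, rt
Reagents that add atoms: sodium iodide, [Na+].[I-]
Why: Markovnikov hydroiodination of a terminal alkyne with hydrogen iodide generated in the flask places iodine on the internal carbon and gives the 2-iodoalkene.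

Step 10
Reactants: 21 2-iodoprop-2-en-1-ol
Product: 22 tert-butyl[(2-iodoprop-2-en-1-yl)oxy]dimethylsilane
Conditions: TBSCl, imidazole, CH2Cl2, 0 °C → rt
Reagents that add atoms: tert-butyldimethylsilyl chloride, CC(C)(C)[Si](C)(C)Cl
Why: Imidazole-promoted silylation of an unhindered primary alcohol is routine and leaves the vinyl iodide intact.

Step 11
Reactants: 19 the C2 aldehyde; 22 the 2-iodoallyl silyl ether
Product: 24 (3S,4S,5R,6RS)-7-[(tert-butyldimethylsilyloxy)methyl]-6-hydroxy-5-[(E)-2-methylbut-2-enoyloxy]-4-(propan-2-yl)octa-1,7-dien-3-yl (Z)-2-methylbut-2-enoate, via alkenylchromium dichloride 23 (not isolated)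
Conditions: CrCl2 (6 equiv), NiCl2 (2 mol %), DMF, rt
Reagents that add atoms: none
Why: Nozaki–Hiyama–Kishi coupling, in which zerovalent nickel inserts into the C–I bond and hands the alkenyl group to trivalent chromium, giving a reagent that adds only to aldehydes and forms a weakly basic alkoxide, so that both enoate esters, the C3 centre and the position of the tiglate should survive where a 2-lithio- or 2-magnesioallyl ether would endanger them; the new C2 centre needs no control.

Step 12
Reactants: 24 the C2 allylic alcohol (both epimers)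
Product: 25 (3S,4S,5R)-7-[(tert-butyldimethylsilyloxy)methyl]-5-[(E)-2-methylbut-2-enoyloxy]-6-oxo-4-(propan-2-yl)octa-1,7-dien-3-yl (Z)-2-methylbut-2-enoate
Conditions: Dess–Martin periodinane, CH2Cl2, 0 °C → rt
Reagents that add atoms: none
Why: Dess–Martin oxidation of an allylic alcohol converges both C2 epimers on one α-methylene ketone under base-free conditions that should not epimerise C3.

Step 13
Reactants: 25 the acyclic dienone
Product: 26 (4S,5S,6R)-2-[(tert-butyldimethylsilyloxy)methyl]-4-[(Z)-2-methylbut-2-enoyloxy]-6-[(E)-2-methylbut-2-enoyloxy]-5-(propan-2-yl)cyclohex-2-en-1-one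
Conditions: second-generation Hoveyda–Grubbs catalyst RuCl2(H2IMes)(=CH-C6H4-2-O-i-Pr) (10 mol %, in portions; H2IMes = 1,3-dimesitylimidazolidin-2-ylidene), 1,4-benzoquinone (20 mol %), toluene (2 mM), 80 °C, Ar sparge
Reagents that add atoms: none
Why: Ring-closing olefin metathesis, known for enone-containing dienes that give 2-substituted cyclohex-2-enones: the catalyst exchanges its benzylidene at the monosubstituted C6 vinyl group, the C6 ruthenium alkylidene adds across the C1 methylene alkene in a [2+2] step, and cycloreversion of the metallacyclobutane gives the C1=C6 bond and a ruthenium methylidene that carries the cycle on, ethylene being swept out by the argon stream. The cyclohexenone closes by joining the two termini of a six-carbon chain, so the new endocyclic alkene can only be cis and no stereocentre is made, while C3, C4 and C5 are spectators and the neutral medium leaves the epimerisable C3–H alone. The step needs chemoselectivity among four alkenes: the tiglate and angelate alkenes are trisubstituted and electron-poor and should not be taken up, and closure of the C6 alkylidene onto the C5 angelate to a butenolide would in addition force that ester out of its preferred Z conformation. It also needs ring closure to outrun coupling between two vinyl groups, which the high dilution, the three branched sp3 carbons of the tether and the reversibility of vinyl homocoupling should secure. 1,4-Benzoquinone is present to intercept ruthenium hydrides that could move the C6 alkene towards the C5 oxygen.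

Step 14
Reactants: 26 the C7 silyl ether of the target
Product: 27 (4S,5S,6R)-2-(hydroxymethyl)-4-[(Z)-2-methylbut-2-enoyloxy]-6-[(E)-2-methylbut-2-enoyloxy]-5-(propan-2-yl)cyclohex-2-en-1-one (CNP0293256.3)
Conditions: HF·pyridine, pyridine, THF, 0 °C → rt
Reagents that add atoms: none
Why: Fluoride cleavage of a primary allylic silyl ether under buffered acidic conditions spares both enoate esters, gives no base that could epimerise the α-acyloxy ketone centre C3, and frees a C7 hydroxyl too remote from either ester for an easy acyl shift.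

## Compound list

1 | (R)-4-benzyl-1,3-oxazolidin-2-one | O=C1N[C@H](Cc2ccccc2)CO1 | starting material
2 | 3-methylbutanoyl chloride | CC(C)CC(Cl)=O | starting material
3 | N-lithio-(R)-4-benzyl-1,3-oxazolidin-2-one | [Li]N1[C@H](Cc2ccccc2)COC1=O | intermediate
4 | (R)-4-benzyl-3-(3-methylbutanoyl)-1,3-oxazolidin-2-one | CC(C)CC(=O)N1[C@H](Cc2ccccc2)COC1=O | intermediate
5 | (tert-butyldimethylsilyloxy)acetaldehyde | CC(C)(C)[Si](C)(C)OCC=O | starting material
6 | (Z)-dibutylboron enolate of 4 | CC(C)/C=C(\OB(CCCC)CCCC)N1[C@H](Cc2ccccc2)COC1=O | intermediate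
7 | dibutylboron aldolate of 8 | O=C([C@H](C(C)C)[C@@H](OB(CCCC)CCCC)CO[Si](C)(C)C(C)(C)C)N1[C@H](Cc2ccccc2)COC1=O | intermediate
8 | (R)-4-benzyl-3-[(2R,3R)-4-(tert-butyldimethylsilyloxy)-3-hydroxy-2-(propan-2-yl)butanoyl]-1,3-oxazolidin-2-one | O=C([C@H](C(C)C)[C@@H](O)CO[Si](C)(C)C(C)(C)C)N1[C@H](Cc2ccccc2)COC1=O | intermediate
9 | (2R,3R)-4-(tert-butyldimethylsilyloxy)-3-hydroxy-N-methoxy-N-methyl-2-(propan-2-yl)butanamide | CON(C)C(=O)[C@H](C(C)C)[C@@H](O)CO[Si](C)(C)C(C)(C)C | intermediate
10 | bis(bromomagnesium) salt of the tetrahedral vinyl adduct of 9 (new carbinolamine centre undefined) | C=CC(O[Mg]Br)(N(C)OC)[C@H](C(C)C)[C@@H](O[Mg]Br)CO[Si](C)(C)C(C)(C)C | intermediate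
11 | (4R,5R)-6-(tert-butyldimethylsilyloxy)-5-hydroxy-4-(propan-2-yl)hex-1-en-3-one | C=CC(=O)[C@H](C(C)C)[C@@H](O)CO[Si](C)(C)C(C)(C)C | intermediate
12 | tiglaldehyde, (E)-2-methylbut-2-enal | C/C=C(\C)C=O | starting material
13 | hemiacetal of 11 and tiglaldehyde at O3 (drawn metal-free, bound to samarium in the flask; hemiacetal centre undefined) | C=CC(=O)[C@H](C(C)C)[C@@H](OC(O)/C(C)=C/C)CO[Si](C)(C)C(C)(C)C | intermediate
14 | (2R,3S,4S)-1-(tert-butyldimethylsilyloxy)-4-hydroxy-3-(propan-2-yl)hex-5-en-2-yl (E)-2-methylbut-2-enoate | O[C@@H](C=C)[C@H](C(C)C)[C@@H](OC(=O)/C(C)=C/C)CO[Si](C)(C)C(C)(C)C | intermediate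
15 | angelic acid, (Z)-2-methylbut-2-enoic acid | C/C=C(/C)C(=O)O | starting material
16 | (Z)-2-methylbut-2-enoic 2,4,6-trichlorobenzoic anhydride | C/C=C(/C)C(=O)OC(=O)c1c(Cl)cc(Cl)cc1Cl | intermediate
17 | (3S,4S,5R)-6-(tert-butyldimethylsilyloxy)-5-[(E)-2-methylbut-2-enoyloxy]-4-(propan-2-yl)hex-1-en-3-yl (Z)-2-methylbut-2-enoate | C/C=C(/C)C(=O)O[C@@H](C=C)[C@H](C(C)C)[C@@H](OC(=O)/C(C)=C/C)CO[Si](C)(C)C(C)(C)C | intermediate
18 | (3S,4S,5R)-6-hydroxy-5-[(E)-2-methylbut-2-enoyloxy]-4-(propan-2-yl)hex-1-en-3-yl (Z)-2-methylbut-2-enoate | C/C=C(/C)C(=O)O[C@@H](C=C)[C@H](C(C)C)[C@@H](OC(=O)/C(C)=C/C)CO | intermediate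
19 | (3S,4S,5R)-5-[(E)-2-methylbut-2-enoyloxy]-6-oxo-4-(propan-2-yl)hex-1-en-3-yl (Z)-2-methylbut-2-enoate | C/C=C(/C)C(=O)O[C@@H](C=C)[C@H](C(C)C)[C@@H](OC(=O)/C(C)=C/C)C=O | intermediate
20 | prop-2-yn-1-ol | C#CCO | starting material
21 | 2-iodoprop-2-en-1-ol | C=C(I)CO | intermediate
22 | tert-butyl[(2-iodoprop-2-en-1-yl)oxy]dimethylsilane | C=C(I)CO[Si](C)(C)C(C)(C)C | intermediate
23 | [3-(tert-butyldimethylsilyloxy)prop-1-en-2-yl]chromium dichloride | C=C(CO[Si](C)(C)C(C)(C)C)[Cr](Cl)Cl | intermediate
24 | (3S,4S,5R,6RS)-7-[(tert-butyldimethylsilyloxy)methyl]-6-hydroxy-5-[(E)-2-methylbut-2-enoyloxy]-4-(propan-2-yl)octa-1,7-dien-3-yl (Z)-2-methylbut-2-enoate | C/C=C(/C)C(=O)O[C@@H](C=C)[C@H](C(C)C)[C@@H](OC(=O)/C(C)=C/C)C(O)C(=C)CO[Si](C)(C)C(C)(C)C | intermediate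
25 | (3S,4S,5R)-7-[(tert-butyldimethylsilyloxy)methyl]-5-[(E)-2-methylbut-2-enoyloxy]-6-oxo-4-(propan-2-yl)octa-1,7-dien-3-yl (Z)-2-methylbut-2-enoate | C/C=C(/C)C(=O)O[C@@H](C=C)[C@H](C(C)C)[C@@H](OC(=O)/C(C)=C/C)C(=O)C(=C)CO[Si](C)(C)C(C)(C)C | intermediate
26 | (4S,5S,6R)-2-[(tert-butyldimethylsilyloxy)methyl]-4-[(Z)-2-methylbut-2-enoyloxy]-6-[(E)-2-methylbut-2-enoyloxy]-5-(propan-2-yl)cyclohex-2-en-1-one | C/C=C(/C)C(=O)O[C@H]1C=C(CO[Si](C)(C)C(C)(C)C)C(=O)[C@H](OC(=O)/C(C)=C/C)[C@H]1C(C)C | intermediate
27 | (4S,5S,6R)-2-(hydroxymethyl)-4-[(Z)-2-methylbut-2-enoyloxy]-6-[(E)-2-methylbut-2-enoyloxy]-5-(propan-2-yl)cyclohex-2-en-1-one | C/C=C(/C)C(=O)O[C@H]1C=C(CO)C(=O)[C@H](OC(=O)/C(C)=C/C)[C@H]1C(C)C | target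

## Step count and risks

Total step count: 14. Longest linear sequence: 12 (steps 1–8 and 11–14). Steps 9 and 10 form the side branch.

**Step 13 (key step).** The hindered, electron-poor 1,1-disubstituted C1 alkene may be taken up too slowly. Catalyst decay, coupling between vinyl groups of two molecules or migration of the C6 alkene could then overtake ring closure.
- The fallback exchanges the order of ring closure and oxidation, so that the ruthenium alkylidene meets an electron-richer allylic-alcohol alkene instead of an enone. It sets out from 24 and comes back at 26.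
- Ring-closing metathesis of 24 with the second-generation Grubbs catalyst RuCl2(H2IMes)(PCy3)(=CHPh) in refluxing CH2Cl2 at high dilution should give the cyclohexenol F1 as its two C2 epimers.
- Dess–Martin oxidation of both epimers should then converge on 26.

**Step 5.** Hemiacetal formation and hydride release from a conjugated, α-branched aldehyde may be slow. During that time the β-hydroxy vinyl ketone could be lost by intramolecular oxa-Michael closure or polymerisation, or the tiglate could drift from O3 to O5.
- The fallback separates reduction from ester placement and tells the two oxygens apart through the neighbouring C2 oxygen. It sets out from 11 and comes back at 17, replacing steps 5 and 6.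
- Hydroxyl-directed reduction with Me4NBH(OAc)3 in MeCN/AcOH at −30 °C (Evans–Saksena) should give the anti-diol F2, and HF·pyridine then frees the triol F3.
- 2,2-Dimethoxypropane with pyridinium tosylate should close the five-membered ring on the terminal 1,2-diol in preference to a dioxane on the anti-1,3-diol, giving the C2,C3-acetonide F4 with only O5 free.
- The mixed anhydride 16 in toluene at 80 °C gives the angelate acetonide F5, and aqueous acetic acid opens it to the C2,C3-diol F6.
- TBSCl and imidazole at 0 °C silylate the primary hydroxyl to the C2 silyl ether F7. Steglich esterification with tiglic acid (EDC·HCl, DMAP) then gives 17.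

**Step 6.** The activated angeloyl unit may isomerise from Z to E. Acylation of the hindered C5 hydroxyl may also be so slow at 80 °C that a 1,3-shift of the tiglate sets in.
- The fallback builds the Z-alkene on the ester instead of transferring it. It sets out from 14 and comes back at 17.
- Carbodiimide coupling of 14 with 2-[bis(2,2,2-trifluoroethoxy)phosphoryl]propanoic acid at room temperature should give the phosphonopropionate F8.
- Still–Gennari olefination of F8 with acetaldehyde (KN(SiMe3)2, 18-crown-6, THF, −78 °C) should form the angelate alkene Z-selectively and deliver 17.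

## Further compounds

F1 | step 13 | 2-[(tert-butyldimethylsilyloxy)methyl]-4-[(Z)-2-methylbut-2-enoyloxy]-6-[(E)-2-methylbut-2-enoyloxy]-5-(propan-2-yl)cyclohex-2-en-1-ol (C2 epimers; C3 R, C4 S, C5 S in the route numbering) | C/C=C(/C)C(=O)O[C@H]1C=C(CO[Si](C)(C)C(C)(C)C)C(O)[C@H](OC(=O)/C(C)=C/C)[C@H]1C(C)C
F2 | step 5 | (3S,4S,5R)-6-(tert-butyldimethylsilyloxy)-4-(propan-2-yl)hex-1-ene-3,5-diol | O[C@@H](C=C)[C@H](C(C)C)[C@@H](O)CO[Si](C)(C)C(C)(C)C
F3 | step 5 | open-chain C2,C3,C5-triol, 3-(propan-2-yl)hex-5-ene-1,2,4-triol with the configuration of F2 | O[C@@H](C=C)[C@H](C(C)C)[C@@H](O)CO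
F4 | step 5 | C2,C3-acetonide of F3 with free C5 hydroxyl | O[C@@H](C=C)[C@H](C(C)C)[C@@H]1COC(C)(C)O1
F5 | step 5 | C5 angelate of F4 | C/C=C(/C)C(=O)O[C@@H](C=C)[C@H](C(C)C)[C@@H]1COC(C)(C)O1
F6 | step 5 | C5 angelate with free C2 and C3 hydroxyls | C/C=C(/C)C(=O)O[C@@H](C=C)[C@H](C(C)C)[C@@H](O)CO
F7 | step 5 | C5 angelate, C2 tert-butyldimethylsilyl ether, free C3 hydroxyl | C/C=C(/C)C(=O)O[C@@H](C=C)[C@H](C(C)C)[C@@H](O)CO[Si](C)(C)C(C)(C)C
F8 | step 6 | 2-[bis(2,2,2-trifluoroethoxy)phosphoryl]propanoate of 14 at O5 (phosphonate α-carbon undefined) | CC(P(=O)(OCC(F)(F)F)OCC(F)(F)F)C(=O)O[C@@H](C=C)[C@H](C(C)C)[C@@H](OC(=O)/C(C)=C/C)CO[Si](C)(C)C(C)(C)C
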